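**Strategy.** All three members share a trans-(2S,3S)-2-hydroxymethyl-3-syringyl-2,3-dihydro-1,4-benzodioxine with a three-carbon chain on C6. They differ at C8 (H or OMe) and at the chain terminus (CHO or CH2OH). Shared intermediate 11 is the protected 8-bromo-6-carbaldehyde: C8–Br becomes H or OMe, and the aldehyde becomes the enal. The trunk opens the dioxane ring at O4–C4a (stereoretentive aryl etherification) and traces the C2/C3 diad to a racemic α-aryloxy β-keto ester made from symmetric 2,6-dibromo-4-cyanophenol. The key step, a transfer-hydrogenative dynamic kinetic resolution, exploits that ring carbon C2 is then flanked by ketone and ester and so racemises freely: one reduction sets both oxygenated ring stereocentres (C2, C3) from the racemate. Of the two equivalent ortho C–Br bonds, one later closes the ring at C4a and the other is left as the C8 handle.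

Key step: step 5
Shared intermediate: compound 11

Assumption: the ring is numbered O1–C2(CH2OH)–C3(aryl)–O4, which puts the side chain on C6 and the variable position on C8; the three given SMILES then all describe the trans-(2S,3S) series.

**Trunk**

Step 1
Reactants: 1 acetosyringone (4'-hydroxy-3',5'-dimethoxyacetophenone)
Product: 2 1-[3,5-dimethoxy-4-(methoxymethoxy)phenyl]ethanone
Conditions: MOMCl, i-Pr2NEt, CH2Cl2, 0 °C to rt
Reagents that add atoms: chloromethyl methyl ether, COCCl
Why: Williamson-type O-alkylation (MOM protection) of the acidic syringyl phenol; the acetal should survive every later basic, hydridic and Pd step and is released only in the final acidic operation.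

Step 2
Reactants: 2 1-[3,5-dimethoxy-4-(methoxymethoxy)phenyl]ethanone
Product: 3 methyl 3-[3,5-dimethoxy-4-(methoxymethoxy)phenyl]-3-oxopropanoate
Conditions: NaH, (MeO)2CO, toluene, reflux; then dilute HCl, 0 °C
Reagents that add atoms: dimethyl carbonate, COC(=O)OC
Why: Crossed Claisen condensation of the methyl ketone enolate with non-enolisable dimethyl carbonate, driven to completion by deprotonation of the β-keto ester product.

Step 3
Reactants: 3 methyl 3-[3,5-dimethoxy-4-(methoxymethoxy)phenyl]-3-oxopropanoate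
Product: 4 methyl 2-bromo-3-[3,5-dimethoxy-4-(methoxymethoxy)phenyl]-3-oxopropanoate (racemic)
Conditions: NBS (1.05 equiv), NH4OAc (cat.), Et2O, rt
Reagents that add atoms: N-bromosuccinimide, O=C1CCC(=O)N1Br
Why: Electrophilic α-bromination of the 1,3-dicarbonyl enol, which should be much faster than bromination of the acyl-deactivated arene and stops at the monobromide by stoichiometry under neutral conditions that spare the MOM acetal.

Step 4
Reactants: 4 methyl 2-bromo-3-[3,5-dimethoxy-4-(methoxymethoxy)phenyl]-3-oxopropanoate; 5 3,5-dibromo-4-hydroxybenzonitrile (bromoxynil)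
Product: 6 methyl 2-(2,6-dibromo-4-cyanophenoxy)-3-[3,5-dimethoxy-4-(methoxymethoxy)phenyl]-3-oxopropanoate (racemic)
Conditions: KHCO3, DMF, rt to 40 °C
Reagents that add atoms: none
Why: Williamson SN2 O-alkylation at a doubly carbonyl-activated C–Br; bicarbonate is expected to deprotonate only the strongly acidic phenol and not bromide 4, which therefore stays electrophilic, and the symmetric phenol has a single OH so no regiochemical question arises.

Step 5
Reactants: 6 methyl 2-(2,6-dibromo-4-cyanophenoxy)-3-[3,5-dimethoxy-4-(methoxymethoxy)phenyl]-3-oxopropanoate (racemic)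
Product: 7 methyl (2R,3S)-2-(2,6-dibromo-4-cyanophenoxy)-3-hydroxy-3-[3,5-dimethoxy-4-(methoxymethoxy)phenyl]propanoate (syn)
Conditions: RuCl[(R,R)-TsDPEN](p-cymene) (2 mol%), HCO2H–Et3N (5:2), CH2Cl2, 30 °C
Reagents that add atoms: none
Why: Noyori-type outer-sphere asymmetric transfer hydrogenation with dynamic kinetic resolution: Ru–H and N–H are delivered together to the C3 ketone while the C2–H, acidified by ketone, ester and aryloxy group, is exchanged by Et3N through the enol, so the two enantiomers of 6 should interconvert faster than either is reduced. The closest known reaction type is the transfer-hydrogenative DKR of α-alkoxy β-keto esters, which gives syn α-alkoxy β-hydroxy esters. No ring is closed here; the dioxane ring is closed in step 8 by a bond formation that touches neither stereocentre. C3 (3S) is set by the catalyst, the (R,R)-ligand orienting the aryl ketone as in the acetophenone mnemonic, and C2 (2R) follows from the matched syn-selective transition state, the mismatched enantiomer being drained through racemisation. The step needs reduction of the ketone only and a syn outcome: the future aldehyde is deliberately carried as a nitrile, which like the ester, the C–Br bonds and the MOM acetal is inert to Ru–H, and any anti isomer is to be removed at this stage because it would end as the cis ring.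

Step 6
Reactants: 7 methyl (2R,3S)-2-(2,6-dibromo-4-cyanophenoxy)-3-hydroxy-3-[3,5-dimethoxy-4-(methoxymethoxy)phenyl]propanoate
Product: 9 3,5-dibromo-4-{[(1S,2S)-1,3-dihydroxy-1-[3,5-dimethoxy-4-(methoxymethoxy)phenyl]propan-2-yl]oxy}benzaldehyde, via the corresponding benzaldimine 8 (not isolated)
Conditions: DIBAL-H (5.5 equiv), CH2Cl2, −78 to 0 °C; then aq. Rochelle salt, then 1 M aq. HCl, 0 °C, brief
Reagents that add atoms: water, O
Why: DIBAL reduction takes the ester to the primary alcohol while the aryl nitrile stops at the N-aluminio aldimine, which is hydrolysed to the aldehyde only on work-up, so the aldehyde never meets hydride; no stereocentre is touched (the C2 descriptor changes from R to S only through CIP priorities).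

Step 7
Reactants: 9 3,5-dibromo-4-{[(1S,2S)-1,3-dihydroxy-1-[3,5-dimethoxy-4-(methoxymethoxy)phenyl]propan-2-yl]oxy}benzaldehyde
Product: 10 3,5-dibromo-4-{[(1S,2S)-3-[(tert-butyldimethylsilyl)oxy]-1-hydroxy-1-[3,5-dimethoxy-4-(methoxymethoxy)phenyl]propan-2-yl]oxy}benzaldehyde
Conditions: TBSCl (1.05 equiv), imidazole, CH2Cl2, 0 °C
Reagents that add atoms: tert-butyldimethylsilyl chloride, CC(C)(C)[Si](C)(C)Cl
Why: Sterically controlled silylation of the primary over the hindered secondary benzylic hydroxyl, which leaves only the benzylic OH free so that the regioisomeric dioxane through the primary oxygen cannot form in step 8.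

Step 8
Reactants: 10 3,5-dibromo-4-{[(1S,2S)-3-[(tert-butyldimethylsilyl)oxy]-1-hydroxy-1-[3,5-dimethoxy-4-(methoxymethoxy)phenyl]propan-2-yl]oxy}benzaldehyde
Product: 11 (2S,3S)-8-bromo-2-{[(tert-butyldimethylsilyl)oxy]methyl}-3-[3,5-dimethoxy-4-(methoxymethoxy)phenyl]-2,3-dihydro-1,4-benzodioxine-6-carbaldehyde (trans)
Conditions: tBuBrettPhos Pd G3 (5 mol%), Cs2CO3, toluene, 70 °C
Reagents that add atoms: none
Why: Buchwald–Hartwig-type intramolecular C(aryl)–O etherification: oxidative addition into either of the two equivalent ortho C–Br bonds and C–O reductive elimination close the dioxane ring without breaking the carbinol C–O bond, so C3 is retained and the syn diad becomes the trans ring, while the second bromide has no partner and stays as the C8 handle (non-polar solvent and a weak heterogeneous base are chosen to disfavour base-induced aryl migration).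

Branch to CNP0211211.1 (compound 14)

Step 9
Reactants: 11 (2S,3S)-8-bromo-2-{[(tert-butyldimethylsilyl)oxy]methyl}-3-[3,5-dimethoxy-4-(methoxymethoxy)phenyl]-2,3-dihydro-1,4-benzodioxine-6-carbaldehyde
Product: 12 (2S,3S)-2-{[(tert-butyldimethylsilyl)oxy]methyl}-3-[3,5-dimethoxy-4-(methoxymethoxy)phenyl]-2,3-dihydro-1,4-benzodioxine-6-carbaldehyde
Conditions: Pd(OAc)2 (5 mol%), PPh3, HCO2H, Et3N, DMF, 70 °C
Reagents that add atoms: none
Why: Pd-catalysed transfer hydrodehalogenation (oxidative addition, formate decarboxylation to Pd–H, C–H reductive elimination) acts at C8 because it is the only carbon–halogen bond, while the aldehyde, the aryl and benzylic ethers, the acetal and the silyl ether offer Pd(0) nothing to insert into under these conditions.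

Step 10
Reactants: 12 (2S,3S)-2-{[(tert-butyldimethylsilyl)oxy]methyl}-3-[3,5-dimethoxy-4-(methoxymethoxy)phenyl]-2,3-dihydro-1,4-benzodioxine-6-carbaldehyde
Product: 14 CNP0211211.1, (E)-3-[(2S,3S)-2-(hydroxymethyl)-3-(4-hydroxy-3,5-dimethoxyphenyl)-2,3-dihydro-1,4-benzodioxin-6-yl]prop-2-enal, via the protected 6-[2-(1,3-dioxolan-2-yl)ethenyl] compound (E/Z) 13 (not isolated)
Conditions: (1,3-dioxolan-2-ylmethyl)triphenylphosphonium bromide, t-BuOK, THF, 0 °C to rt; then 2 M aq. HCl, THF, rt to 40 °C
Reagents that add atoms: (1,3-dioxolan-2-ylmethyl)triphenylphosphonium bromide, [Br-].C1COC(C[P+](c2ccccc2)(c2ccccc2)c2ccccc2)O1; water, O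
Why: Wittig olefination of the only aldehyde with the acetal-masked two-carbon ylide, followed by one acidic operation that hydrolyses the dioxolane to the conjugated enal with equilibration to the (E)-isomer and cleaves the MOM and TBS groups; the stereocentres are not involved, and should the benzylic C3–O4 ether ionise it is expected to reclose to the favoured trans ring.

Branch to the target (compound 17)

Step 11
Reactants: 11 (2S,3S)-8-bromo-2-{[(tert-butyldimethylsilyl)oxy]methyl}-3-[3,5-dimethoxy-4-(methoxymethoxy)phenyl]-2,3-dihydro-1,4-benzodioxine-6-carbaldehyde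
Product: 15 (2S,3S)-2-{[(tert-butyldimethylsilyl)oxy]methyl}-3-[3,5-dimethoxy-4-(methoxymethoxy)phenyl]-8-methoxy-2,3-dihydro-1,4-benzodioxine-6-carbaldehyde
Conditions: tBuBrettPhos Pd G3 (3 mol%), Cs2CO3, MeOH (10 equiv), toluene, 70 °C
Reagents that add atoms: methanol, CO
Why: Buchwald–Hartwig-type C–O cross-coupling of methanol occurs at C8 because it carries the only C–Br bond; the bulky biaryl phosphine should favour C–O reductive elimination over β-hydride elimination from Pd–OMe, and the non-enolisable aldehyde, acetal and silyl ether tolerate carbonate.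

Step 12
Reactants: 15 (2S,3S)-2-{[(tert-butyldimethylsilyl)oxy]methyl}-3-[3,5-dimethoxy-4-(methoxymethoxy)phenyl]-8-methoxy-2,3-dihydro-1,4-benzodioxine-6-carbaldehyde
Product: 17 (E)-3-[(2S,3S)-2-(hydroxymethyl)-3-(4-hydroxy-3,5-dimethoxyphenyl)-8-methoxy-2,3-dihydro-1,4-benzodioxin-6-yl]prop-2-enal, via the protected 6-[2-(1,3-dioxolan-2-yl)ethenyl]-8-methoxy compound (E/Z) 16 (not isolated)
Conditions: (1,3-dioxolan-2-ylmethyl)triphenylphosphonium bromide, t-BuOK, THF, 0 °C to rt; then 2 M aq. HCl, THF, rt to 40 °C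
Reagents that add atoms: (1,3-dioxolan-2-ylmethyl)triphenylphosphonium bromide, [Br-].C1COC(C[P+](c2ccccc2)(c2ccccc2)c2ccccc2)O1; water, O
Why: The same Wittig olefination and acidic unmasking as in step 10: the only aldehyde is homologated, acid gives the (E)-enal and removes MOM and TBS, and the ring stereocentres are not involved.

Branch to CID11188887 (compound 18)

Step 13
Reactants: 17 target
Product: 18 CID11188887, (E)-3-[(2S,3S)-2-(hydroxymethyl)-3-(4-hydroxy-3,5-dimethoxyphenyl)-8-methoxy-2,3-dihydro-1,4-benzodioxin-6-yl]prop-2-en-1-ol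
Conditions: NaBH4, CeCl3·7H2O, MeOH, 0 °C
Reagents that add atoms: none
Why: Luche reduction: the Ce(III)-activated aldehyde carbon takes the hard methoxyborohydride in a 1,2-sense, so the conjugated C=C is kept, and the free phenol, the primary alcohol and the aryl ethers are not reducible by borohydride.

**Compound list**

1 | acetosyringone | CC(=O)c1cc(OC)c(O)c(OC)c1 | starting material
2 | 1-[3,5-dimethoxy-4-(methoxymethoxy)phenyl]ethanone | CC(=O)c1cc(OC)c(OCOC)c(OC)c1 | intermediate
3 | methyl 3-[3,5-dimethoxy-4-(methoxymethoxy)phenyl]-3-oxopropanoate | COC(=O)CC(=O)c1cc(OC)c(OCOC)c(OC)c1 | intermediate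
4 | methyl 2-bromo-3-[3,5-dimethoxy-4-(methoxymethoxy)phenyl]-3-oxopropanoate (racemic) | COC(=O)C(Br)C(=O)c1cc(OC)c(OCOC)c(OC)c1 | intermediate
5 | 3,5-dibromo-4-hydroxybenzonitrile (bromoxynil) | N#Cc1cc(Br)c(O)c(Br)c1 | starting material
6 | methyl 2-(2,6-dibromo-4-cyanophenoxy)-3-[3,5-dimethoxy-4-(methoxymethoxy)phenyl]-3-oxopropanoate (racemic) | COC(=O)C(Oc1c(Br)cc(C#N)cc1Br)C(=O)c1cc(OC)c(OCOC)c(OC)c1 | intermediate
7 | methyl (2R,3S)-2-(2,6-dibromo-4-cyanophenoxy)-3-hydroxy-3-[3,5-dimethoxy-4-(methoxymethoxy)phenyl]propanoate | COC(=O)[C@H](Oc1c(Br)cc(C#N)cc1Br)[C@@H](O)c1cc(OC)c(OCOC)c(OC)c1 | intermediate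
8 | 3,5-dibromo-4-{[(1S,2S)-1,3-dihydroxy-1-[3,5-dimethoxy-4-(methoxymethoxy)phenyl]propan-2-yl]oxy}benzaldimine | OC[C@H](Oc1c(Br)cc(C=N)cc1Br)[C@@H](O)c1cc(OC)c(OCOC)c(OC)c1 | intermediate
9 | 3,5-dibromo-4-{[(1S,2S)-1,3-dihydroxy-1-[3,5-dimethoxy-4-(methoxymethoxy)phenyl]propan-2-yl]oxy}benzaldehyde | OC[C@H](Oc1c(Br)cc(C=O)cc1Br)[C@@H](O)c1cc(OC)c(OCOC)c(OC)c1 | intermediate
10 | 3,5-dibromo-4-{[(1S,2S)-3-[(tert-butyldimethylsilyl)oxy]-1-hydroxy-1-[3,5-dimethoxy-4-(methoxymethoxy)phenyl]propan-2-yl]oxy}benzaldehyde | CC(C)(C)[Si](C)(C)OC[C@H](Oc1c(Br)cc(C=O)cc1Br)[C@@H](O)c1cc(OC)c(OCOC)c(OC)c1 | intermediate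
11 | (2S,3S)-8-bromo-2-{[(tert-butyldimethylsilyl)oxy]methyl}-3-[3,5-dimethoxy-4-(methoxymethoxy)phenyl]-2,3-dihydro-1,4-benzodioxine-6-carbaldehyde | COCOc1c(OC)cc([C@@H]2Oc3cc(C=O)cc(Br)c3O[C@H]2CO[Si](C)(C)C(C)(C)C)cc1OC | intermediate
12 | (2S,3S)-2-{[(tert-butyldimethylsilyl)oxy]methyl}-3-[3,5-dimethoxy-4-(methoxymethoxy)phenyl]-2,3-dihydro-1,4-benzodioxine-6-carbaldehyde | COCOc1c(OC)cc([C@@H]2Oc3cc(C=O)ccc3O[C@H]2CO[Si](C)(C)C(C)(C)C)cc1OC | intermediate
13 | tert-butyl{[(2S,3S)-3-[3,5-dimethoxy-4-(methoxymethoxy)phenyl]-6-[2-(1,3-dioxolan-2-yl)ethenyl]-2,3-dihydro-1,4-benzodioxin-2-yl]methoxy}dimethylsilane (E/Z) | COCOc1c(OC)cc([C@@H]2Oc3cc(C=CC4OCCO4)ccc3O[C@H]2CO[Si](C)(C)C(C)(C)C)cc1OC | intermediate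
14 | CNP0211211.1 | COc1cc([C@@H]2Oc3cc(/C=C/C=O)ccc3O[C@H]2CO)cc(OC)c1O | target
15 | (2S,3S)-2-{[(tert-butyldimethylsilyl)oxy]methyl}-3-[3,5-dimethoxy-4-(methoxymethoxy)phenyl]-8-methoxy-2,3-dihydro-1,4-benzodioxine-6-carbaldehyde | COCOc1c(OC)cc([C@@H]2Oc3cc(C=O)cc(OC)c3O[C@H]2CO[Si](C)(C)C(C)(C)C)cc1OC | intermediate
16 | tert-butyl{[(2S,3S)-3-[3,5-dimethoxy-4-(methoxymethoxy)phenyl]-6-[2-(1,3-dioxolan-2-yl)ethenyl]-8-methoxy-2,3-dihydro-1,4-benzodioxin-2-yl]methoxy}dimethylsilane (E/Z) | COCOc1c(OC)cc([C@@H]2Oc3cc(C=CC4OCCO4)cc(OC)c3O[C@H]2CO[Si](C)(C)C(C)(C)C)cc1OC | intermediate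
17 | (E)-3-[(2S,3S)-2-(hydroxymethyl)-3-(4-hydroxy-3,5-dimethoxyphenyl)-8-methoxy-2,3-dihydro-1,4-benzodioxin-6-yl]prop-2-enal | COc1cc([C@@H]2Oc3cc(/C=C/C=O)cc(OC)c3O[C@H]2CO)cc(OC)c1O | target
18 | CID11188887 | COc1cc([C@@H]2Oc3cc(/C=C/CO)cc(OC)c3O[C@H]2CO)cc(OC)c1O | target

Totals for CNP0211211.1 (compound 14): total step count 10, longest linear sequence 10
Totals for the target (compound 17): total step count 10, longest linear sequence 10
Totals for CID11188887 (compound 18): total step count 11, longest linear sequence 11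

**Steps most likely to fail**

Step 5. With the bulky 2,6-dibromoaryloxy group the syn/anti discrimination of the dynamic kinetic resolution may be poor, or reduction may outrun racemisation. The fallback sets both centres by an auxiliary-controlled aldol instead. It sets out from 5, which is alkylated with (R)-4-benzyl-3-(bromoacetyl)oxazolidin-2-one (K2CO3, acetone) to give (R)-4-benzyl-3-[(2,6-dibromo-4-cyanophenoxy)acetyl]oxazolidin-2-one F1. Its Z-boron enolate (Bu2BOTf, i-Pr2NEt, CH2Cl2, −78 °C) is added to 3,5-dimethoxy-4-(methoxymethoxy)benzaldehyde F2 (from syringaldehyde with MOMCl and i-Pr2NEt) in an Evans syn-glycolate aldol, which should give (R)-4-benzyl-3-[(2R,3S)-2-(2,6-dibromo-4-cyanophenoxy)-3-hydroxy-3-[3,5-dimethoxy-4-(methoxymethoxy)phenyl]propanoyl]oxazolidin-2-one F3. Reductive removal of the auxiliary (LiBH4, THF, MeOH, 0 °C) gives 3,5-dibromo-4-{[(1S,2S)-1,3-dihydroxy-1-[3,5-dimethoxy-4-(methoxymethoxy)phenyl]propan-2-yl]oxy}benzonitrile F4. DIBAL-H then reduces only the nitrile, and after hydrolytic work-up the route is rejoined at 9.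

Step 8. β-Hydride elimination from the palladium alkoxide of the secondary benzylic alcohol (ketone formation with loss of bromide) or base-induced O-to-O aryl migration onto the acceptor-substituted ring may compete with ring closure. The fallback removes the para acceptor and changes the metal manifold. It sets out from 10, which is converted (HC(OMe)3, cat. PPTS, MeOH, 0 °C, short) into 3,5-dibromo-4-{[(1S,2S)-3-[(tert-butyldimethylsilyl)oxy]-1-hydroxy-1-[3,5-dimethoxy-4-(methoxymethoxy)phenyl]propan-2-yl]oxy}benzaldehyde dimethyl acetal F5. Copper-catalysed Ullmann etherification (CuI, 3,4,7,8-tetramethyl-1,10-phenanthroline, Cs2CO3, toluene, 100 °C), which has no β-hydride elimination channel, should close the ring to (2S,3S)-8-bromo-2-{[(tert-butyldimethylsilyl)oxy]methyl}-6-(dimethoxymethyl)-3-[3,5-dimethoxy-4-(methoxymethoxy)phenyl]-2,3-dihydro-1,4-benzodioxine F6. Brief mild hydrolysis (aq. oxalic acid, THF, 0 °C) returns to the route at 11.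

Step 4. Displacement by the weakly nucleophilic, doubly ortho-substituted phenoxide may be slow, and halophilic attack on bromine (debromination of 4) may take over. The fallback forms the same C–O bond by carbenoid insertion. It sets out from 3, which undergoes Regitz diazo transfer (4-acetamidobenzenesulfonyl azide, Et3N, MeCN) to methyl 2-diazo-3-[3,5-dimethoxy-4-(methoxymethoxy)phenyl]-3-oxopropanoate F7. Rh2(OAc)4-catalysed O–H insertion into phenol 5 (1,2-dichloroethane, 80 °C), which is favoured by an acidic O–H and is little affected by ortho substituents, returns to the route at 6.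

Further compounds
F1 | step 5 | (R)-4-benzyl-3-[(2,6-dibromo-4-cyanophenoxy)acetyl]oxazolidin-2-one | N#Cc1cc(Br)c(OCC(=O)N2[C@H](Cc3ccccc3)COC2=O)c(Br)c1
F2 | step 5 | 3,5-dimethoxy-4-(methoxymethoxy)benzaldehyde | COCOc1c(OC)cc(C=O)cc1OC
F3 | step 5 | (R)-4-benzyl-3-[(2R,3S)-2-(2,6-dibromo-4-cyanophenoxy)-3-hydroxy-3-[3,5-dimethoxy-4-(methoxymethoxy)phenyl]propanoyl]oxazolidin-2-one | O=C([C@H](Oc1c(Br)cc(C#N)cc1Br)[C@@H](O)c1cc(OC)c(OCOC)c(OC)c1)N1[C@H](Cc2ccccc2)COC1=O
F4 | step 5 | 3,5-dibromo-4-{[(1S,2S)-1,3-dihydroxy-1-[3,5-dimethoxy-4-(methoxymethoxy)phenyl]propan-2-yl]oxy}benzonitrile | OC[C@H](Oc1c(Br)cc(C#N)cc1Br)[C@@H](O)c1cc(OC)c(OCOC)c(OC)c1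
F5 | step 8 | 3,5-dibromo-4-{[(1S,2S)-3-[(tert-butyldimethylsilyl)oxy]-1-hydroxy-1-[3,5-dimethoxy-4-(methoxymethoxy)phenyl]propan-2-yl]oxy}benzaldehyde dimethyl acetal | CC(C)(C)[Si](C)(C)OC[C@H](Oc1c(Br)cc(C(OC)OC)cc1Br)[C@@H](O)c1cc(OC)c(OCOC)c(OC)c1
F6 | step 8 | (2S,3S)-8-bromo-2-{[(tert-butyldimethylsilyl)oxy]methyl}-6-(dimethoxymethyl)-3-[3,5-dimethoxy-4-(methoxymethoxy)phenyl]-2,3-dihydro-1,4-benzodioxine | COCOc1c(OC)cc([C@@H]2Oc3cc(C(OC)OC)cc(Br)c3O[C@H]2CO[Si](C)(C)C(C)(C)C)cc1OC
F7 | step 4 | methyl 2-diazo-3-[3,5-dimethoxy-4-(methoxymethoxy)phenyl]-3-oxopropanoate | COC(=O)C(=[N+]=[N-])C(=O)c1cc(OC)c(OCOC)c(OC)c1
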